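**Remarks on the chemistry.** Enolised di- and triketones are drawn as one tautomer each, and CIP descriptors refer to the tautomer drawn. Compound 4 is taken as a purchased material.

## Analysis of the target

Oblongifolin B is a type B polyprenylated acylphloroglucinol. Its core is a bicyclo[3.3.1]nonane-2,4,9-trione in which C3 carries a 3,4-dihydroxybenzoyl group, so that C2–C3–C4 and the aroyl carbonyl form an enolised, chelated β-triketone. The numbering used here is C1 (prenyl bridgehead next to CMe2), C2, C3 (aroyl), C4, C5 (second prenyl bridgehead), C6 (CH2), C7 (CH–geranyl), C8 (CMe2) and C9 (bridging ketone). Ring A is C1–C2–C3–C4–C5–C9 and ring B is C1–C8–C7–C6–C5–C9.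

There are three stereocentres, (1S,5S,7R) in the tautomer drawn. C1 and C5 are quaternary bridgeheads and are tied to each other by the one-carbon bridge, so fixing one fixes the other. At C7 the geranyl group is exo: equatorial on a chair ring B and trans to the C2–C3–C4 bridge.

The sensitive groups are the catechol (oxidation, hydrogen-atom donation), four trisubstituted alkenes that cyclise onto enol oxygen under acid, and the acidic, chelating triketone.

The hard parts are the run of congested carbons C1 (quaternary), C8 (quaternary) and C7, and the quaternary C5 between two carbonyls. An enolate acylation or alkylation at C5 gives a non-enolisable product and so has no thermodynamic sink.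

The strategy rests on one feature. C5 lies between the C4 and C9 carbonyls and is joined through C6H2 to C7, which sits next to the quaternary C8 on C1. Ring B is therefore the 6-endo adduct of a C5 1,3-dicarbonyl radical to the terminal carbon of a 1,1-dimethylallyl group on C1. What is left is a dearomatised acylphloroglucinol.

## Retrosynthetic reasoning

**21 from 20.** The two aryl silyl ethers are removed last. The catechol must stay masked through the radical and nickel steps, because a free catechol quenches radicals and is oxidised by the iodinating agent. Fluoride cleavage is the one deprotection that touches neither the alkenes nor the triketone.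

**20 from 16 and 17.** The C7–CH2 bond to the geranyl chain is cut. The atom-transfer ring closure leaves a secondary iodide at exactly this carbon, and the whole (E)-configured chain can come from the acetate 17. The forward reaction has to capture the C7 radical on the exo face and join it to the unsubstituted allyl terminus without scrambling the alkene. An allylic acetate is used because an allylic bromide would insert zinc and add to the C9 and aroyl ketones. The acidic enol is silylated in the flask for this step only.

**16 from 13 and 14.** The C5–C6 bond is cut. This is the only ring-B bond whose formation makes the quaternary C5 irreversibly and without an enolate equilibrium. It also uses the carbonyl-flanked C5 as the radical site and the vinyl terminus as the acceptor. The forward step must iodinate C5, close ring B 6-endo, and set C5 from C1.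

The enols are left free. A methyl ether on the C2 oxygen would block C3 outright, but I see no dependable way to put it there. O-alkylation of 12 or 13 would fall on the unchelated oxygen at C9, which would shut down C5. Methylating one ortho phenol before the sigmatropic shift makes the two ortho carbons inequivalent, with the bias toward the wrong one. Radicals of free dearomatised acylphloroglucinol enols are known to bond through the alkyl-bearing carbon, which is the selectivity needed.

**13 from 12, and 12 from 11.** The C1–C8 bond between two quaternary carbons is cut by a retro-Claisen shift. A [3,3] shift is the one reaction type that makes such a bond routinely, and the allyl inversion turns an O-prenyl group into the 1,1-dimethylallyl group. Because both ortho phenols of 11 are free, the two ortho carbons are equivalent and there is no regiochemical question. The shift creates C1 as a racemate. An enantioselective version on this substrate is not established, so the enantiomers of 12 are separated at once, before any material is spent on the later steps.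

**11 from 9 and 10.** The aryl O–prenyl bond is cut. The para hydroxyl is the only unchelated phenol, and a Mitsunobu etherification cannot C-alkylate.

**9 from 7 and 8.** The two aryl–prenyl bonds are cut. The symmetric triol 7 has two equivalent nucleophilic ring carbons.

**7 from 6, 6 from 3 and 4, 3 from 1.** The aryl–carbonyl bond is cut. The catechol is silylated on the acid 1 before the ketone is made, because the pentahydroxy benzophenone cannot be silylated on the catechol alone: its most acidic phenol is on the other ring. The phloroglucinol ring is brought in as the tribenzyl ether 4. This allows an acylation without a metal Lewis acid and a hydrogenolysis that leaves the silyl ethers alone.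

## Alternatives that were turned down

**Alternative 1:** The C5–C9 and C2–C3 bonds are cut back to an open chain that carries a malonate diester at C1, a ketone with C5 as its α-carbon, and a methyl group that becomes C3. In the forward step a tert-butoxide base drives two Claisen condensations in sequence. The C5 enolate attacks one ester to close ring B, then the methyl ketone enolate attacks the other to close ring A, giving the trione A1.
- For it: both rings and both bridgeheads form in one operation, no alkene competes, and A1 is the kind of trione whose C3 aroylation is routine. On chemoselectivity it is stronger than the radical route.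
- Against it: the first acylation joins a fully substituted enolate carbon to an ester on a quaternary carbon that is itself next to a quaternary carbon. It gives a non-enolisable β-dicarbonyl, so nothing drives it and retro-Claisen cleavage stays open. The kinetic enolate is the methyl one. C1 is defined only by which of two diastereotopic esters reacts. The open chain still needs the C1–C8 bond and an enantioselective C7, and the aroyl group and its deprotection are still to come.
- Comparison: the chosen route makes C5 by an irreversible radical bond and takes the skeleton from a phloroglucinol in six steps, at the price of a resolution.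

**Alternative 2:** The C1–C8 bond is cut back to a Birch-type cyclohexadiene bis(enol ether) that carries, on its quaternary carbon, the prenyl group and a side chain ending in a tertiary acetate. In the forward step a silyl triflate ionises the acetate, one of the two enol ether carbons captures the C8 cation to close ring B, and loss of the O-methyl group gives the C9 ketone of A2.
- For it: the desymmetrisation relays a single side-chain stereocentre to the quaternary C5. This is real absolute stereocontrol where the chosen route has only a resolution. C1 is still tertiary when the crowded bond forms.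
- Against it: a tertiary cation and a strong Lewis acid meet the geranyl and prenyl alkenes, which invites cation–alkene cyclisation and alkene migration. A2 also still lacks the C1 prenyl group, the C2 oxygen and the aroyl group, so five or more steps follow.
- Comparison: the chosen route keeps the alkenes away from acid and is shorter. It gives up catalytic enantiocontrol.

**Alternative 3:** The C4–C5 bond is cut back to an enol lactone in which the C4 acyl carbon hangs on the oxygen of the C9 enol. In the forward step a nucleophilic pyridine catalyst opens the lactone to an acylpyridinium ion and the C9 enolate, and C5 attacks C4 to give the carbocyclic ring A of A3.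
- For it: O-to-C acyl transfer is a known reaction type, and C3 is blocked by the vinylogous ester. The stereocentres are set on a monocyclic ketone, and A3 is one aroylation and two deprotections from the target. On C3/C5 selectivity and on the endgame it is stronger.
- Against it: C-acylation at the fully substituted C5 gives a strained, non-enolisable bridged diketone with no deprotonation sink, so the lactone may be the resting state. The cyclohexanone precursor, with quaternary C1 beside quaternary C8 and two further substituted carbons, is a long synthesis.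
- Comparison: the chosen radical closure is kinetically controlled and its precursor is six steps from commercial materials.

Key step: step 8

## Route

**Step 1**
Reactants: 1 3,4-dihydroxybenzoic acid
Product: 3 3,4-bis(tert-butyldimethylsilyloxy)benzoic acid, via silyl ester 2 (not isolated)
Conditions: t-BuMe2SiCl (3.3 equiv), imidazole, DMF, 25 °C; then AcOH, THF/H2O, 25 °C
Reagents that add atoms: tert-butyldimethylsilyl chloride, CC(C)(C)[Si](C)(C)Cl
Why: Silylation of both phenols and the acid, then selective hydrolysis of the silyl ester, which is far more labile than an aryl silyl ether; the catechol is masked here because it cannot be silylated selectively once the phloroglucinol ring is attached.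

**Step 2**
Reactants: 3 3,4-bis(tert-butyldimethylsilyloxy)benzoic acid; 4 1,3,5-tris(benzyloxy)benzene
Product: 6 [3,4-bis(tert-butyldimethylsilyloxy)phenyl][2,4,6-tris(benzyloxy)phenyl]methanone, via mixed anhydride 5 (not isolated)
Conditions: (CF3CO)2O, CH2Cl2, 0 → 25 °C
Reagents that add atoms: none
Why: Friedel–Crafts acylation through the aroyl trifluoroacetate; a 1,3,5-trialkoxybenzene is nucleophilic enough to react without a metal Lewis acid, so silyl and benzyl ethers survive, and the ketone formed is deactivated against a second acylation.

**Step 3**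
Reactants: 6 [3,4-bis(tert-butyldimethylsilyloxy)phenyl][2,4,6-tris(benzyloxy)phenyl]methanone
Product: 7 [3,4-bis(tert-butyldimethylsilyloxy)phenyl](2,4,6-trihydroxyphenyl)methanone
Conditions: H2 (1 atm), Pd/C, EtOAc, 25 °C
Reagents that add atoms: none
Why: Hydrogenolysis of the three benzyl ethers before any alkene is present; aryl silyl ethers and the electron-rich, chelated diaryl ketone are inert under these conditions.

**Step 4**
Reactants: 7 [3,4-bis(tert-butyldimethylsilyloxy)phenyl](2,4,6-trihydroxyphenyl)methanone; 8 1-bromo-3-methylbut-2-ene
Product: 9 [3,4-bis(tert-butyldimethylsilyloxy)phenyl][2,4,6-trihydroxy-3,5-bis(3-methylbut-2-en-1-yl)phenyl]methanone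
Conditions: 8 (2.1 equiv), DBU, THF, 0 °C
Reagents that add atoms: 1-bromo-3-methylbut-2-ene (8), CC(C)=CCBr
Why: C-alkylation of the ambident acylphloroglucinol phenoxide at its two equivalent ring carbons; the anhydrous amidine base is used in place of aqueous hydroxide so that the aryl silyl ethers are not cleaved.

**Step 5**
Reactants: 9 [3,4-bis(tert-butyldimethylsilyloxy)phenyl][2,4,6-trihydroxy-3,5-bis(3-methylbut-2-en-1-yl)phenyl]methanone; 10 3-methylbut-2-en-1-ol
Product: 11 [3,4-bis(tert-butyldimethylsilyloxy)phenyl][2,6-dihydroxy-3,5-bis(3-methylbut-2-en-1-yl)-4-(3-methylbut-2-en-1-yloxy)phenyl]methanone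
Conditions: 10, PPh3, i-PrO2CN=NCO2i-Pr, THF, 0 °C
Reagents that add atoms: 3-methylbut-2-en-1-ol (10), CC(C)=CCO
Why: Mitsunobu etherification of the para hydroxyl, the most acidic and the only unchelated phenol; unlike a base-mediated alkylation it cannot C-alkylate the ring to the gem-diprenyl trione.

**Step 6**
Reactants: 11 [3,4-bis(tert-butyldimethylsilyloxy)phenyl][2,6-dihydroxy-3,5-bis(3-methylbut-2-en-1-yl)-4-(3-methylbut-2-en-1-yloxy)phenyl]methanone
Product: 12 rac-2-[3,4-bis(tert-butyldimethylsilyloxy)benzoyl]-3,5-dihydroxy-6-(2-methylbut-3-en-2-yl)-4,6-bis(3-methylbut-2-en-1-yl)cyclohexa-2,4-dien-1-one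
Conditions: PhMe, 110 °C, sealed tube
Reagents that add atoms: none
Why: Aromatic Claisen rearrangement onto an already substituted ortho carbon; the two ortho carbons are equivalent, the allyl inversion delivers the 1,1-dimethylallyl group and forms the C1–C8 bond between two quaternary carbons, and the dienone, which cannot rearomatise, is drained by tautomerisation to the chelated enol. C1 is formed as a racemate.

**Step 7**
Reactants: 12 rac-2-[3,4-bis(tert-butyldimethylsilyloxy)benzoyl]-3,5-dihydroxy-6-(2-methylbut-3-en-2-yl)-4,6-bis(3-methylbut-2-en-1-yl)cyclohexa-2,4-dien-1-one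
Product: 13 (6S)-2-[3,4-bis(tert-butyldimethylsilyloxy)benzoyl]-3,5-dihydroxy-6-(2-methylbut-3-en-2-yl)-4,6-bis(3-methylbut-2-en-1-yl)cyclohexa-2,4-dien-1-one
Conditions: preparative SFC, amylose tris(3,5-dimethylphenylcarbamate) phase, CO2/MeOH, 0.1% HCO2H
Reagents that add atoms: none
Why: Resolution of the racemate on a chiral stationary phase at the first chiral intermediate, with an acidic modifier to suppress tailing of the enol; the (S) enantiomer is the one whose C1 matches the target, to be confirmed later through the heavy-atom derivative 16.

**Step 8**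
Reactants: 13 (6S)-2-[3,4-bis(tert-butyldimethylsilyloxy)benzoyl]-3,5-dihydroxy-6-(2-methylbut-3-en-2-yl)-4,6-bis(3-methylbut-2-en-1-yl)cyclohexa-2,4-dien-1-one; 14 N-iodosuccinimide
Product: 16 (1S,5S,7R)-3-[3,4-bis(tert-butyldimethylsilyloxy)benzoyl]-4-hydroxy-7-iodo-8,8-dimethyl-1,5-bis(3-methylbut-2-en-1-yl)bicyclo[3.3.1]non-3-ene-2,9-dione, via iodo dione 15 (not isolated)
Conditions: 14 (1.0 equiv), CH2Cl2, −40 → 0 °C; then Et3B (0.3 equiv), air, CH2Cl2 (0.01 M), 0 → 25 °C
Reagents that add atoms: N-iodosuccinimide (14), O=C1CCC(=O)N1I
Why: N-Iodosuccinimide iodinates the enolic C5, the only unchelated enol carbon (C3 lies in the hindered, aroyl-chelated triketone, and an iodine placed there would pass on to C5), to give the tertiary α-iodo-1,3-diketone 15. Ethyl radicals from Et3B and oxygen abstract this weakly bound iodine; the planar C5 radical, delocalised over the C4 and C9 carbonyls, adds to the terminal carbon C6 of the 1,1-dimethylallyl group, and the secondary C7 radical takes iodine from a further molecule of 15, so the chain needs no reductant and a slow ring closure is not punished. The closest known reaction types are the iodine-atom-transfer cyclisation of α-iodo-1,3-dicarbonyl compounds and the oxidative radical cyclisations of dearomatised acylphloroglucinol enols, which bond through this same ring carbon and not through the acyl-bearing one. Ring B closes 6-endo-trig through a chair-like array; 5-exo attack at C7 is disfavoured by the C9 carbonyl inside the forming ring and by the quaternary C8 next to C7. C5 is set by C1: the three-atom tether can reach C5 only on the face of ring A on which C1 holds it, so the C5 prenyl group is forced to the other face. C7 is set by iodine transfer to the exo face, away from ring A, and is formed again in step 9 in any case. The selectivity the step needs is addition to the vinyl group in preference to 5-exo addition to the trisubstituted alkene of the C1 prenyl group on the opposite face; the substrate offers a strain-free six-membered transition state, a gem-dimethyl tether and an unhindered CH2 terminus against a strained bicyclo[3.2.1] transition state, but the prenyl alkene is the more electron-rich partner for this electrophilic radical, so this competition is the main risk of the route.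

**Step 9**
Reactants: 16 (1S,5S,7R)-3-[3,4-bis(tert-butyldimethylsilyloxy)benzoyl]-4-hydroxy-7-iodo-8,8-dimethyl-1,5-bis(3-methylbut-2-en-1-yl)bicyclo[3.3.1]non-3-ene-2,9-dione; 17 (2E)-3,7-dimethylocta-2,6-dien-1-yl acetate
Product: 20 (1S,5S,7R)-3-[3,4-bis(tert-butyldimethylsilyloxy)benzoyl]-7-[(2E)-3,7-dimethylocta-2,6-dien-1-yl]-4-hydroxy-8,8-dimethyl-1,5-bis(3-methylbut-2-en-1-yl)bicyclo[3.3.1]non-3-ene-2,9-dione, via iodide trimethylsilyl enol ether 18 (not isolated), via coupled trimethylsilyl enol ether 19 (not isolated)
Conditions: MeC(OSiMe3)=NSiMe3, CH2Cl2, 25 °C, evaporate; 17 (2 equiv), NiCl2·MeOCH2CH2OMe (10 mol%), 4,4′,4″-tri-tert-butyl-2,2′:6′,2″-terpyridine (10 mol%), Zn, THF/DMA, 40 °C; aq. citric acid work-up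
Reagents that add atoms: (2E)-3,7-dimethylocta-2,6-dien-1-yl acetate (17), CC(C)=CCC/C(C)=C/COC(C)=O
Why: Transient silylation removes the acidic enol proton; the nickel-catalysed reductive cross-electrophile coupling of a secondary alkyl iodide with an allylic acetate then turns the iodide into the C7 radical, which meets the allylnickel species on the exo face because ring A blocks the endo face, and reductive elimination at the unsubstituted allyl terminus gives the exo geranyl group with the (E) alkene kept. The acetate is chosen because an allylic bromide would insert zinc and add to the ketones; the silyl enol ether is hydrolysed on work-up.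

**Step 10**
Reactants: 20 (1S,5S,7R)-3-[3,4-bis(tert-butyldimethylsilyloxy)benzoyl]-7-[(2E)-3,7-dimethylocta-2,6-dien-1-yl]-4-hydroxy-8,8-dimethyl-1,5-bis(3-methylbut-2-en-1-yl)bicyclo[3.3.1]non-3-ene-2,9-dione
Product: 21 oblongifolin B, (1S,5S,7R)-3-(3,4-dihydroxybenzoyl)-7-[(2E)-3,7-dimethylocta-2,6-dien-1-yl]-4-hydroxy-8,8-dimethyl-1,5-bis(3-methylbut-2-en-1-yl)bicyclo[3.3.1]non-3-ene-2,9-dione
Conditions: Bu4NF, AcOH, THF, 0 °C
Reagents that add atoms: none
Why: Fluoride cleavage of the two aryl silyl ethers, buffered with acetic acid so that neither the catecholate nor the triketone enolate is exposed to base and air; alkenes and stereocentres are not touched.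

## Compound list

1 | 3,4-dihydroxybenzoic acid | O=C(O)c1ccc(O)c(O)c1 | starting material
2 | tert-butyldimethylsilyl 3,4-bis(tert-butyldimethylsilyloxy)benzoate | CC(C)(C)[Si](C)(C)OC(=O)c1ccc(O[Si](C)(C)C(C)(C)C)c(O[Si](C)(C)C(C)(C)C)c1 | intermediate
3 | 3,4-bis(tert-butyldimethylsilyloxy)benzoic acid | O=C(O)c1ccc(O[Si](C)(C)C(C)(C)C)c(O[Si](C)(C)C(C)(C)C)c1 | intermediate
4 | 1,3,5-tris(benzyloxy)benzene | c1ccc(COc2cc(OCc3ccccc3)cc(OCc3ccccc3)c2)cc1 | starting material
5 | 3,4-bis(tert-butyldimethylsilyloxy)benzoic trifluoroacetic anhydride | O=C(OC(=O)C(F)(F)F)c1ccc(O[Si](C)(C)C(C)(C)C)c(O[Si](C)(C)C(C)(C)C)c1 | intermediate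
6 | [3,4-bis(tert-butyldimethylsilyloxy)phenyl][2,4,6-tris(benzyloxy)phenyl]methanone | O=C(c1ccc(O[Si](C)(C)C(C)(C)C)c(O[Si](C)(C)C(C)(C)C)c1)c1c(OCc2ccccc2)cc(OCc2ccccc2)cc1OCc1ccccc1 | intermediate
7 | [3,4-bis(tert-butyldimethylsilyloxy)phenyl](2,4,6-trihydroxyphenyl)methanone | O=C(c1ccc(O[Si](C)(C)C(C)(C)C)c(O[Si](C)(C)C(C)(C)C)c1)c1c(O)cc(O)cc1O | intermediate
8 | 1-bromo-3-methylbut-2-ene (prenyl bromide) | CC(C)=CCBr | starting material
9 | [3,4-bis(tert-butyldimethylsilyloxy)phenyl][2,4,6-trihydroxy-3,5-bis(3-methylbut-2-en-1-yl)phenyl]methanone | CC(C)=CCc1c(O)c(CC=C(C)C)c(O)c(C(=O)c2ccc(O[Si](C)(C)C(C)(C)C)c(O[Si](C)(C)C(C)(C)C)c2)c1O | intermediate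
10 | 3-methylbut-2-en-1-ol | CC(C)=CCO | starting material
11 | [3,4-bis(tert-butyldimethylsilyloxy)phenyl][2,6-dihydroxy-3,5-bis(3-methylbut-2-en-1-yl)-4-(3-methylbut-2-en-1-yloxy)phenyl]methanone | CC(C)=CCOc1c(CC=C(C)C)c(O)c(C(=O)c2ccc(O[Si](C)(C)C(C)(C)C)c(O[Si](C)(C)C(C)(C)C)c2)c(O)c1CC=C(C)C | intermediate
12 | rac-2-[3,4-bis(tert-butyldimethylsilyloxy)benzoyl]-3,5-dihydroxy-6-(2-methylbut-3-en-2-yl)-4,6-bis(3-methylbut-2-en-1-yl)cyclohexa-2,4-dien-1-one | C=CC(C)(C)C1(CC=C(C)C)C(=O)C(C(=O)c2ccc(O[Si](C)(C)C(C)(C)C)c(O[Si](C)(C)C(C)(C)C)c2)=C(O)C(CC=C(C)C)=C1O | intermediate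
13 | (6S)-2-[3,4-bis(tert-butyldimethylsilyloxy)benzoyl]-3,5-dihydroxy-6-(2-methylbut-3-en-2-yl)-4,6-bis(3-methylbut-2-en-1-yl)cyclohexa-2,4-dien-1-one | C=CC(C)(C)[C@]1(CC=C(C)C)C(=O)C(C(=O)c2ccc(O[Si](C)(C)C(C)(C)C)c(O[Si](C)(C)C(C)(C)C)c2)=C(O)C(CC=C(C)C)=C1O | intermediate
14 | N-iodosuccinimide | O=C1CCC(=O)N1I | starting material
15 | 2-[3,4-bis(tert-butyldimethylsilyloxy)benzoyl]-3-hydroxy-4-iodo-6-(2-methylbut-3-en-2-yl)-4,6-bis(3-methylbut-2-en-1-yl)cyclohex-2-ene-1,5-dione, quaternary carbon C6 arranged as in 13, both epimers at the iodinated carbon | C=CC(C)(C)[C@]1(CC=C(C)C)C(=O)C(C(=O)c2ccc(O[Si](C)(C)C(C)(C)C)c(O[Si](C)(C)C(C)(C)C)c2)=C(O)C(I)(CC=C(C)C)C1=O | intermediate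
16 | (1S,5S,7R)-3-[3,4-bis(tert-butyldimethylsilyloxy)benzoyl]-4-hydroxy-7-iodo-8,8-dimethyl-1,5-bis(3-methylbut-2-en-1-yl)bicyclo[3.3.1]non-3-ene-2,9-dione (iodine exo) | I[C@@H]1C[C@]2(CC=C(C)C)C(=O)[C@@](CC=C(C)C)(C(=O)C(C(=O)c3ccc(O[Si](C)(C)C(C)(C)C)c(O[Si](C)(C)C(C)(C)C)c3)=C2O)C1(C)C | intermediate
17 | (2E)-3,7-dimethylocta-2,6-dien-1-yl acetate (geranyl acetate) | CC(C)=CCC/C(C)=C/COC(C)=O | starting material
18 | 4-O-trimethylsilyl enol ether of 16 | I[C@@H]1C[C@]2(CC=C(C)C)C(=O)[C@@](CC=C(C)C)(C(=O)C(C(=O)c3ccc(O[Si](C)(C)C(C)(C)C)c(O[Si](C)(C)C(C)(C)C)c3)=C2O[Si](C)(C)C)C1(C)C | intermediate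
19 | 4-O-trimethylsilyl enol ether of 20 | CC(C)=CCC/C(C)=C/C[C@@H]1C[C@]2(CC=C(C)C)C(=O)[C@@](CC=C(C)C)(C(=O)C(C(=O)c3ccc(O[Si](C)(C)C(C)(C)C)c(O[Si](C)(C)C(C)(C)C)c3)=C2O[Si](C)(C)C)C1(C)C | intermediate
20 | (1S,5S,7R)-3-[3,4-bis(tert-butyldimethylsilyloxy)benzoyl]-7-[(2E)-3,7-dimethylocta-2,6-dien-1-yl]-4-hydroxy-8,8-dimethyl-1,5-bis(3-methylbut-2-en-1-yl)bicyclo[3.3.1]non-3-ene-2,9-dione (geranyl exo) | CC(C)=CCC/C(C)=C/C[C@@H]1C[C@]2(CC=C(C)C)C(=O)[C@@](CC=C(C)C)(C(=O)C(C(=O)c3ccc(O[Si](C)(C)C(C)(C)C)c(O[Si](C)(C)C(C)(C)C)c3)=C2O)C1(C)C | intermediate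
21 | oblongifolin B, (1S,5S,7R)-3-(3,4-dihydroxybenzoyl)-7-[(2E)-3,7-dimethylocta-2,6-dien-1-yl]-4-hydroxy-8,8-dimethyl-1,5-bis(3-methylbut-2-en-1-yl)bicyclo[3.3.1]non-3-ene-2,9-dione | CC(C)=CCC/C(C)=C/C[C@@H]1C[C@]2(CC=C(C)C)C(=O)[C@@](CC=C(C)C)(C(=O)C(C(=O)c3ccc(O)c(O)c3)=C2O)C1(C)C | target

## Step count and uncertain steps

Total: 10 steps. Longest linear sequence: 10 steps, from 1 to 21; compound 4 enters in step 2.

**Step 8 (key step).** The most likely failure is capture of the C5 radical by the trisubstituted alkene of the C1 prenyl group. That is a 5-exo closure to a bicyclo[3.2.1]octane, and it competes with the wanted 6-endo closure because this electrophilic radical prefers the more electron-rich alkene.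

The fallback changes the spectator groups and adds a late metathesis. It sets out from 7 and returns at 16.
- C-alkylation of 7 with (E)-1-bromobut-2-ene under the conditions of step 4 would give the dicrotyl triol F1.
- Mitsunobu etherification with 10 would give the prenyl ether F2.
- The Claisen shift would give the racemic dicrotyl dienone F3, and resolution would give its (S) enantiomer F4.
- Iodination to the dicrotyl iodo dione F5 and atom-transfer cyclisation as in step 8 would give the dicrotyl bicyclic iodide F6.
- Cross-metathesis of F6 with 2-methylbut-2-ene and the second-generation Grubbs catalyst would turn both crotyl groups into prenyl groups and give 16.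

A 1,2-disubstituted alkene is a poorer partner for the C5 radical than the prenyl group: its 5-exo adduct is only a secondary radical, and its 6-endo mode must attack a substituted carbon.

**Step 6.** The likely failure is that the 1,1-dimethylallyl group moves on at the temperature the shift needs. It can do so by a Cope shift to the aroyl-bearing carbon or by ionisation and recombination to an ordinary prenyl group.

The fallback replaces the sigmatropic route by an allylic substitution. It sets out from 9 and returns at 12. tert-Butyl 2-methylbut-3-en-2-yl carbonate F7 would be made from the tertiary alcohol. It would then be used with [Ir(cod)Cl]2 and a phosphoramidite ligand to reverse-prenylate the prenyl-bearing ring carbon of 9, giving 12. This type of substitution is established for 3-substituted indoles, where the same bond between two quaternary carbons is formed.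

**Step 9.** The likely failure is slow capture of the neopentyl-type C7 radical by nickel. That leads to simple reduction of the C–I bond, or to loss of the (E) geometry through isomerisation of the allylnickel intermediate.

The fallback replaces the reductive coupling by a preformed organometallic. It sets out from 16 and returns at 20. After silylation to 18, zinc insertion (Zn, LiCl, THF) would give the exo organozinc iodide F8. The carbon–zinc bond can equilibrate to the equatorial position. A Negishi coupling of F8 with geranyl chloride under Pd2(dba)3 and tri(2-furyl)phosphine would give 19, and acidic work-up would give 20.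

**Step 4.** The likely failure is over-alkylation to a gem-diprenyl dearomatised product, together with O-alkylation, which would lower the yield of 9.

The fallback changes the mechanism from phenoxide alkylation to electrophilic aromatic substitution. It sets out from 7 and returns at 9. Friedel–Crafts prenylation of 7 with 2-methylbut-3-en-2-ol and BF3·OEt2 in dioxane at 25 °C cannot dearomatise the ring or alkylate oxygen.

**Step 7.** The likely failure is peak broadening from tautomer exchange of the acidic enol and low loading on the chiral phase.

The fallback is a classical resolution. It sets out from 12 and returns at 13. Crystallisation of 12 with 1-phenylethylamine of the appropriate handedness would give the less soluble diastereomeric salt, the 1-phenylethylammonium salt of 13 F9, and acidification would give 13. The amine enantiomer that crystallises with 13 would be fixed in a first screen.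

## Further compounds

F1 | step 8 | [3,4-bis(tert-butyldimethylsilyloxy)phenyl][3,5-bis((2E)-but-2-en-1-yl)-2,4,6-trihydroxyphenyl]methanone | C/C=C/Cc1c(O)c(C/C=C/C)c(O)c(C(=O)c2ccc(O[Si](C)(C)C(C)(C)C)c(O[Si](C)(C)C(C)(C)C)c2)c1O
F2 | step 8 | [3,4-bis(tert-butyldimethylsilyloxy)phenyl][3,5-bis((2E)-but-2-en-1-yl)-2,6-dihydroxy-4-(3-methylbut-2-en-1-yloxy)phenyl]methanone | C/C=C/Cc1c(O)c(C(=O)c2ccc(O[Si](C)(C)C(C)(C)C)c(O[Si](C)(C)C(C)(C)C)c2)c(O)c(C/C=C/C)c1OCC=C(C)C
F3 | step 8 | rac-2-[3,4-bis(tert-butyldimethylsilyloxy)benzoyl]-4,6-bis((2E)-but-2-en-1-yl)-3,5-dihydroxy-6-(2-methylbut-3-en-2-yl)cyclohexa-2,4-dien-1-one | C=CC(C)(C)C1(C/C=C/C)C(=O)C(C(=O)c2ccc(O[Si](C)(C)C(C)(C)C)c(O[Si](C)(C)C(C)(C)C)c2)=C(O)C(C/C=C/C)=C1O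
F4 | step 8 | (6S)-2-[3,4-bis(tert-butyldimethylsilyloxy)benzoyl]-4,6-bis((2E)-but-2-en-1-yl)-3,5-dihydroxy-6-(2-methylbut-3-en-2-yl)cyclohexa-2,4-dien-1-one | C=CC(C)(C)[C@]1(C/C=C/C)C(=O)C(C(=O)c2ccc(O[Si](C)(C)C(C)(C)C)c(O[Si](C)(C)C(C)(C)C)c2)=C(O)C(C/C=C/C)=C1O
F5 | step 8 | 2-[3,4-bis(tert-butyldimethylsilyloxy)benzoyl]-4,6-bis((2E)-but-2-en-1-yl)-3-hydroxy-4-iodo-6-(2-methylbut-3-en-2-yl)cyclohex-2-ene-1,5-dione, quaternary carbon as in F4 | C=CC(C)(C)[C@]1(C/C=C/C)C(=O)C(C(=O)c2ccc(O[Si](C)(C)C(C)(C)C)c(O[Si](C)(C)C(C)(C)C)c2)=C(O)C(I)(C/C=C/C)C1=O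
F6 | step 8 | 3-[3,4-bis(tert-butyldimethylsilyloxy)benzoyl]-1,5-bis((2E)-but-2-en-1-yl)-4-hydroxy-7-iodo-8,8-dimethylbicyclo[3.3.1]non-3-ene-2,9-dione, configured as 16 | I[C@@H]1C[C@]2(C/C=C/C)C(=O)[C@@](C/C=C/C)(C(=O)C(C(=O)c3ccc(O[Si](C)(C)C(C)(C)C)c(O[Si](C)(C)C(C)(C)C)c3)=C2O)C1(C)C
F7 | step 6 | tert-butyl 2-methylbut-3-en-2-yl carbonate | CC(C)(C)OC(=O)OC(C)(C)C=C
F8 | step 9 | exo C7 organozinc iodide of 18 | I[Zn][C@@H]1C[C@]2(CC=C(C)C)C(=O)[C@@](CC=C(C)C)(C(=O)C(C(=O)c3ccc(O[Si](C)(C)C(C)(C)C)c(O[Si](C)(C)C(C)(C)C)c3)=C2O[Si](C)(C)C)C1(C)C
F0 | step 4 | none | none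
F9 | step 7 | 1-phenylethylammonium salt of 13, written as its two components, the amine drawn without its configuration | C=CC(C)(C)[C@]1(CC=C(C)C)C(=O)C(C(=O)c2ccc(O[Si](C)(C)C(C)(C)C)c(O[Si](C)(C)C(C)(C)C)c2)=C(O)C(CC=C(C)C)=C1O.CC(N)c1ccccc1
A1 | alternative 1 | 7-geranyl-8,8-dimethyl-1,5-diprenylbicyclo[3.3.1]nonane-2,4,9-trione | CC(C)=CCC/C(C)=C/C[C@@H]1C[C@]2(CC=C(C)C)C(=O)[C@@](CC=C(C)C)(C(=O)CC2=O)C1(C)C
A2 | alternative 2 | 7-geranyl-4-methoxy-8,8-dimethyl-5-prenylbicyclo[3.3.1]non-3-en-9-one | CC(C)=CCC/C(C)=C/C[C@@H]1C[C@]2(CC=C(C)C)C(=O)[C@@H](CC=C2OC)C1(C)C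
A3 | alternative 3 | 7-geranyl-2-methoxy-8,8-dimethyl-1,5-diprenylbicyclo[3.3.1]non-2-ene-4,9-dione | CC(C)=CCC/C(C)=C/C[C@@H]1C[C@]2(CC=C(C)C)C(=O)[C@@](CC=C(C)C)(C(OC)=CC2=O)C1(C)C
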